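**Retrosynthetic overview**

1. The target is a [7.7]paracyclophane (22-membered ring through two resorcinol rings). Locants: ring A carries C1(OCONH2)–C2(Me)–C3…C6–C7(Bu), and C7 sits on C-2 of ring B; ring B carries C14(OCONH2)–C15(Me)–C16…C19–C20(4,4-dichlorobutyl), and C20 sits on C-2 of ring A. Enabling feature: in each 1,3-dihydroxybenzene ring, C-2 (between the two OH) is bonded to a secondary sp3 CH (C7, C20), which is the retron of an enzymatic Friedel–Crafts alkylation with a secondary alkyl chloride.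
2. Last operation: carbamoylation of the C1/C14 diol. Key disconnection: ring A C-2–C20, giving an open-chain seco-chloride (C20–Cl) in which C-2 of ring B is already blocked by C7; a CylK-family Friedel–Crafts alkylase closes the ring with inversion at C20.
3. Seco-chloride: chain B by cross-metathesis at C16=C17 (crotyl alkene on ring B plus a trichlorononene), chain A by cross-metathesis at C3=C4 then diimide; C1/C2 and C14/C15 by catalytic (Z)-crotylboration of aryl aldehydes.
4. Ring B C-2–C7: the same enzyme class used intermolecularly (3,5-dihydroxybenzyl alcohol plus a 5-chlorononene). C7 and C20 are both S but have opposite spatial sense (CHCl2 reverses the CIP ranking at C20), so a one-pot head-to-tail dimerisation cannot give this isomer; the two chlorides come from the two enantiomers of 1,2-epoxy-5-hexene.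
5. Ring order: both benzene rings are bought; the only ring formed is the 22-membered macrocycle, closed last.

Key step: step 16

Assumption: a recombinant CylK-family alkylase (CylK or a close variant) accepts the benzylic-hydroxylated substrates used here and, acting by SN2-type displacement, converts the chloride configuration into the product configuration by inversion.

**Route**

Step 1
Reactants: 1 (R)-2-(but-3-en-1-yl)oxirane; 2 n-propylmagnesium bromide
Product: 3 (5S)-non-1-en-5-ol
Conditions: CuI (10 mol%), THF, −30 → 0 °C; H2O work-up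
Reagents that add atoms: none
Why: Copper-catalysed Grignard opening of a terminal epoxide occurs at the CH2 carbon, so the stereocentre is carried over untouched (descriptor S by CIP ranking only).

Step 2
Reactants: 3 (5S)-non-1-en-5-ol
Product: 4 (5R)-5-chloronon-1-ene
Conditions: PPh3, N-chlorosuccinimide, CH2Cl2, 0 °C → rt
Reagents that add atoms: N-chlorosuccinimide, O=C1CCC(=O)N1Cl
Why: Appel-type chlorination of an unactivated secondary alcohol proceeds by SN2 displacement at the activated carbinol carbon, inverting C5 to R.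

Step 3
Reactants: 5 (S)-2-(but-3-en-1-yl)oxirane; 6 [2-(1,3-dioxolan-2-yl)ethyl]magnesium bromide
Product: 7 (4R)-1-(1,3-dioxolan-2-yl)oct-7-en-4-ol
Conditions: CuI (10 mol%), THF, −30 → 0 °C; H2O work-up
Reagents that add atoms: none
Why: Copper-catalysed Grignard opening at the terminal epoxide carbon installs the masked four-carbon aldehyde arm and leaves the stereocentre untouched.

Step 4
Reactants: 7 (4R)-1-(1,3-dioxolan-2-yl)oct-7-en-4-ol
Product: 8 2-[(4S)-4-chlorooct-7-en-1-yl]-1,3-dioxolane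
Conditions: PPh3, N-chlorosuccinimide, CH2Cl2, 0 °C → rt
Reagents that add atoms: N-chlorosuccinimide, O=C1CCC(=O)N1Cl
Why: Appel-type chlorination with SN2 inversion sets the C–Cl stereocentre (S) under neutral conditions that the dioxolane tolerates.

Step 5
Reactants: 8 2-[(4S)-4-chlorooct-7-en-1-yl]-1,3-dioxolane
Product: 9 (5S)-5-chloronon-8-enal
Conditions: 1 M HCl, THF, rt
Reagents that add atoms: water, O
Why: Acid-catalysed acetal hydrolysis releases the aldehyde without affecting the secondary chloride or the alkene.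

Step 6
Reactants: 9 (5S)-5-chloronon-8-enal
Product: 10 (5S)-5,9,9-trichloronon-1-ene
Conditions: Ph3PO (15 mol%), (COCl)2, CHCl3, rt
Reagents that add atoms: oxalyl chloride, ClC(=O)C(=O)Cl
Why: Phosphine-oxide-catalysed deoxydichlorination of an aldehyde (Appel-type, via Ph3PCl2) converts CHO into CHCl2 without free chlorine, so the alkene and the C–Cl stereocentre are untouched.

Step 7
Reactants: 11 3,5-bis(benzyloxy)benzaldehyde; 12 (Z)-crotylboronic acid pinacol ester
Product: 13 (1R,2S)-1-[3,5-bis(benzyloxy)phenyl]-2-methylbut-3-en-1-ol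
Conditions: (R)-TRIP (5 mol%), toluene, −30 °C; aqueous work-up
Reagents that add atoms: none
Why: Chiral-phosphoric-acid-catalysed crotylboration passes through a closed chair (Zimmerman–Traxler) transition state, so the (Z)-boronate gives the syn product and (R)-TRIP directs attack to the Re face of the aldehyde, setting C1 (R) and C2 (S).

Step 8
Reactants: 14 3,5-dihydroxybenzyl alcohol; 4 (5R)-5-chloronon-1-ene
Product: 15 5-(hydroxymethyl)-2-[(5S)-non-1-en-5-yl]benzene-1,3-diol
Conditions: CylK (recombinant Friedel–Crafts alkylase, 2 mol%), HEPES pH 7.8, NaCl, MgCl2, CaCl2, 5% DMSO, 37 °C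
Reagents that add atoms: none
Why: Biocatalytic Friedel–Crafts alkylation in its known intermolecular mode (resorcinol plus secondary alkyl halide) attacks through C-2 of the resorcinol with inversion, so the (R)-chloride gives (S)-C7, and because the butyl and but-3-enyl arms are nearly isosteric the outcome is dictated by the chloride rather than by any enantiopreference of the enzyme.

Step 9
Reactants: 15 5-(hydroxymethyl)-2-[(5S)-non-1-en-5-yl]benzene-1,3-diol
Product: 16 {3,5-bis(benzyloxy)-4-[(5S)-non-1-en-5-yl]phenyl}methanol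
Conditions: BnBr, K2CO3, DMF, 50 °C
Reagents that add atoms: benzyl bromide, BrCc1ccccc1
Why: Williamson etherification under carbonate base alkylates only the phenols and leaves the benzylic alcohol free.

Step 10
Reactants: 16 {3,5-bis(benzyloxy)-4-[(5S)-non-1-en-5-yl]phenyl}methanol; 13 (1R,2S)-1-[3,5-bis(benzyloxy)phenyl]-2-methylbut-3-en-1-ol
Product: 17 (1R,2S,3E,7S)-1-[3,5-bis(benzyloxy)phenyl]-7-[2,6-bis(benzyloxy)-4-(hydroxymethyl)phenyl]-2-methylundec-3-en-1-ol
Conditions: Hoveyda–Grubbs II (5 mol%), 13 (2 equiv), CH2Cl2, 40 °C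
Reagents that add atoms: none
Why: Olefin cross-metathesis between an unhindered terminal alkene (type I) and an allylically branched alkene (type II, in excess) favours the cross product, and the alkene geometry is irrelevant because the double bond is reduced next.

Step 11
Reactants: 17 (1R,2S,3E,7S)-1-[3,5-bis(benzyloxy)phenyl]-7-[2,6-bis(benzyloxy)-4-(hydroxymethyl)phenyl]-2-methylundec-3-en-1-ol
Product: 18 (1R,2S,7S)-1-[3,5-bis(benzyloxy)phenyl]-7-[2,6-bis(benzyloxy)-4-(hydroxymethyl)phenyl]-2-methylundecan-1-ol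
Conditions: 2-nitrobenzenesulfonylhydrazide, Et3N, CH2Cl2, rt
Reagents that add atoms: none
Why: Diimide reduction transfers H2 in a concerted syn fashion, so the alkene is saturated without migration toward C2 and without hydrogenolysis of benzyl ethers or benzylic alcohols.

Step 12
Reactants: 18 (1R,2S,7S)-1-[3,5-bis(benzyloxy)phenyl]-7-[2,6-bis(benzyloxy)-4-(hydroxymethyl)phenyl]-2-methylundecan-1-ol
Product: 19 3,5-bis(benzyloxy)-4-[(5S,10S,11R)-11-[3,5-bis(benzyloxy)phenyl]-11-hydroxy-10-methylundecan-5-yl]benzaldehyde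
Conditions: TEMPO (10 mol%), PhI(OAc)2, CH2Cl2, rt
Reagents that add atoms: none
Why: TEMPO/PhI(OAc)2 oxidation is selective for the primary benzylic alcohol over the hindered secondary one and stops at the aldehyde.

Step 13
Reactants: 19 3,5-bis(benzyloxy)-4-[(5S,10S,11R)-11-[3,5-bis(benzyloxy)phenyl]-11-hydroxy-10-methylundecan-5-yl]benzaldehyde; 12 (Z)-crotylboronic acid pinacol ester
Product: 20 (1R,2S,7S)-1-[3,5-bis(benzyloxy)phenyl]-7-{2,6-bis(benzyloxy)-4-[(1R,2S)-1-hydroxy-2-methylbut-3-en-1-yl]phenyl}-2-methylundecan-1-ol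
Conditions: (R)-TRIP (5 mol%), toluene, −30 °C; aqueous work-up
Reagents that add atoms: none
Why: The same chiral-phosphoric-acid-catalysed (Z)-crotylboration as in step 7 sets C14 (R) and C15 (S) syn under reagent control, the boronate tolerating the free C1 hydroxyl and the remote stereocentres exerting no influence.

Step 14
Reactants: 20 (1R,2S,7S)-1-[3,5-bis(benzyloxy)phenyl]-7-{2,6-bis(benzyloxy)-4-[(1R,2S)-1-hydroxy-2-methylbut-3-en-1-yl]phenyl}-2-methylundecan-1-ol; 10 (5S)-5,9,9-trichloronon-1-ene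
Product: 21 (1R,2S,7S)-1-[3,5-bis(benzyloxy)phenyl]-7-{2,6-bis(benzyloxy)-4-[(1R,2S,3E,7S)-7,11,11-trichloro-1-hydroxy-2-methylundec-3-en-1-yl]phenyl}-2-methylundecan-1-ol
Conditions: Hoveyda–Grubbs II (5–10 mol%), 10 (3 equiv), CH2Cl2, 40 °C
Reagents that add atoms: none
Why: Olefin cross-metathesis of the allylically branched terminal alkene (type II) with the unhindered chloroalkene (type I, in excess) gives the cross product, the ruthenium carbene tolerating alkyl chlorides and free hydroxyls.

Step 15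
Reactants: 21 (1R,2S,7S)-1-[3,5-bis(benzyloxy)phenyl]-7-{2,6-bis(benzyloxy)-4-[(1R,2S,3E,7S)-7,11,11-trichloro-1-hydroxy-2-methylundec-3-en-1-yl]phenyl}-2-methylundecan-1-ol
Product: 22 5-[(1R,2S,7S)-7-{2,6-dihydroxy-4-[(1R,2S,7R)-7,11,11-trichloro-1-hydroxy-2-methylundecyl]phenyl}-1-hydroxy-2-methylundecyl]benzene-1,3-diol
Conditions: H2 (1 atm), 10% Pd/C, EtOAc, rt
Reagents that add atoms: none
Why: Heterogeneous hydrogenation saturates the alkene and hydrogenolyses the four aryl benzyl ethers in one operation, while unactivated C–Cl bonds and the non-activated benzylic C–OH bonds should survive neutral conditions at 1 atm (the descriptor at C20 changes to R only through CIP ranking).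

Step 16
Reactants: 22 5-[(1R,2S,7S)-7-{2,6-dihydroxy-4-[(1R,2S,7R)-7,11,11-trichloro-1-hydroxy-2-methylundecyl]phenyl}-1-hydroxy-2-methylundecyl]benzene-1,3-diol
Product: 23 (1R,2S,7S,14R,15S,20S)-[7.7]paracyclophane-1,14-diol tetraphenol (the target with both carbamoyloxy groups replaced by OH)
Conditions: CylK (recombinant Friedel–Crafts alkylase, 5 mol%), HEPES pH 7.8, NaCl, MgCl2, CaCl2, 10% DMSO, 0.2 mM substrate, 37 °C
Reagents that add atoms: none
Why: The enzyme binds resorcinol ring A, an active-site base removes a phenolic proton while the chloride is held in the halide pocket, and C-2 of ring A displaces chloride from C20 in an SN2-type Friedel–Crafts alkylation followed by tautomerisation back to the arene. The closest known reactions are the native ring-closing (second) alkylation of this enzyme family in [7.7]paracyclophane biosynthesis and its intermolecular alkylation of resorcinols with secondary alkyl halides. One ring is closed, the 22-membered carbocycle, by intramolecular head-to-tail C-alkylation (22-exo-tet), both benzene rings being present beforehand. The new stereocentre C20 is controlled by the substrate: stereospecific inversion of the (R)-chloride installed in steps 3–4 gives (S)-C20. The step needs C- over O-alkylation at one ring position, the secondary chloride over the CHCl2 terminus, and cyclisation over oligomerisation: C-2 of ring B already bears C7 so only ring A can react, the geminal dichloride is a poor SN2 electrophile, and active-site templating at sub-millimolar concentration favours ring closure, so four phenols and two carbinols need no protection.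

Step 17
Reactants: 23 (1R,2S,7S,14R,15S,20S)-[7.7]paracyclophane-1,14-diol tetraphenol
Product: 25 target CNP0135078.1 (C1,C14-bis-carbamate), via hexakis(N-trichloroacetylcarbamate) 24 (not isolated)
Conditions: Cl3CC(O)NCO (8 equiv), CH2Cl2, 0 °C → rt; then K2CO3, MeOH, rt
Reagents that add atoms: trichloroacetyl isocyanate, O=C=NC(=O)C(Cl)(Cl)Cl
Why: Trichloroacetyl isocyanate carbamoylation acylates all six hydroxyls, and basic methanolysis then removes the trichloroacetyl groups and cleaves the four aryl carbamates (E1cB, phenoxide leaving group) while the two secondary alkyl carbamates persist.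

**Compound list**

1 | (R)-2-(but-3-en-1-yl)oxirane | C=CCC[C@@H]1CO1 | starting material
2 | n-propylmagnesium bromide | CCC[Mg]Br | starting material
3 | (5S)-non-1-en-5-ol | CCCC[C@H](O)CCC=C | intermediate
4 | (5R)-5-chloronon-1-ene | CCCC[C@@H](Cl)CCC=C | intermediate
5 | (S)-2-(but-3-en-1-yl)oxirane | C=CCC[C@H]1CO1 | starting material
6 | [2-(1,3-dioxolan-2-yl)ethyl]magnesium bromide | Br[Mg]CCC1OCCO1 | starting material
7 | (4R)-1-(1,3-dioxolan-2-yl)oct-7-en-4-ol | C=CCC[C@H](O)CCCC1OCCO1 | intermediate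
8 | 2-[(4S)-4-chlorooct-7-en-1-yl]-1,3-dioxolane | C=CCC[C@@H](Cl)CCCC1OCCO1 | intermediate
9 | (5S)-5-chloronon-8-enal | C=CCC[C@@H](Cl)CCCC=O | intermediate
10 | (5S)-5,9,9-trichloronon-1-ene | C=CCC[C@@H](Cl)CCCC(Cl)Cl | intermediate
11 | 3,5-bis(benzyloxy)benzaldehyde | O=Cc1cc(OCc2ccccc2)cc(OCc2ccccc2)c1 | starting material
12 | (Z)-crotylboronic acid pinacol ester | C/C=C\CB1OC(C)(C)C(C)(C)O1 | starting material
13 | (1R,2S)-1-[3,5-bis(benzyloxy)phenyl]-2-methylbut-3-en-1-ol | C=C[C@H](C)[C@@H](O)c1cc(OCc2ccccc2)cc(OCc2ccccc2)c1 | intermediate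
14 | 3,5-dihydroxybenzyl alcohol | OCc1cc(O)cc(O)c1 | starting material
15 | 5-(hydroxymethyl)-2-[(5S)-non-1-en-5-yl]benzene-1,3-diol | CCCC[C@H](c1c(O)cc(CO)cc1O)CCC=C | intermediate
16 | {3,5-bis(benzyloxy)-4-[(5S)-non-1-en-5-yl]phenyl}methanol | CCCC[C@H](c1c(OCc2ccccc2)cc(CO)cc1OCc1ccccc1)CCC=C | intermediate
17 | (1R,2S,3E,7S)-1-[3,5-bis(benzyloxy)phenyl]-7-[2,6-bis(benzyloxy)-4-(hydroxymethyl)phenyl]-2-methylundec-3-en-1-ol | CCCC[C@H](c1c(OCc2ccccc2)cc(CO)cc1OCc1ccccc1)CC/C=C/[C@H](C)[C@@H](O)c1cc(OCc2ccccc2)cc(OCc2ccccc2)c1 | intermediate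
18 | (1R,2S,7S)-1-[3,5-bis(benzyloxy)phenyl]-7-[2,6-bis(benzyloxy)-4-(hydroxymethyl)phenyl]-2-methylundecan-1-ol | CCCC[C@H](c1c(OCc2ccccc2)cc(CO)cc1OCc1ccccc1)CCCC[C@H](C)[C@@H](O)c1cc(OCc2ccccc2)cc(OCc2ccccc2)c1 | intermediate
19 | 3,5-bis(benzyloxy)-4-[(5S,10S,11R)-11-[3,5-bis(benzyloxy)phenyl]-11-hydroxy-10-methylundecan-5-yl]benzaldehyde | CCCC[C@H](c1c(OCc2ccccc2)cc(C=O)cc1OCc1ccccc1)CCCC[C@H](C)[C@@H](O)c1cc(OCc2ccccc2)cc(OCc2ccccc2)c1 | intermediate
20 | (1R,2S,7S)-1-[3,5-bis(benzyloxy)phenyl]-7-{2,6-bis(benzyloxy)-4-[(1R,2S)-1-hydroxy-2-methylbut-3-en-1-yl]phenyl}-2-methylundecan-1-ol | CCCC[C@H](c1c(OCc2ccccc2)cc([C@H](O)[C@@H](C)C=C)cc1OCc1ccccc1)CCCC[C@H](C)[C@@H](O)c1cc(OCc2ccccc2)cc(OCc2ccccc2)c1 | intermediate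
21 | (1R,2S,7S)-1-[3,5-bis(benzyloxy)phenyl]-7-{2,6-bis(benzyloxy)-4-[(1R,2S,3E,7S)-7,11,11-trichloro-1-hydroxy-2-methylundec-3-en-1-yl]phenyl}-2-methylundecan-1-ol | CCCC[C@H](c1c(OCc2ccccc2)cc([C@H](O)[C@@H](C)/C=C/CC[C@@H](Cl)CCCC(Cl)Cl)cc1OCc1ccccc1)CCCC[C@H](C)[C@@H](O)c1cc(OCc2ccccc2)cc(OCc2ccccc2)c1 | intermediate
22 | 5-[(1R,2S,7S)-7-{2,6-dihydroxy-4-[(1R,2S,7R)-7,11,11-trichloro-1-hydroxy-2-methylundecyl]phenyl}-1-hydroxy-2-methylundecyl]benzene-1,3-diol (seco-chloride) | CCCC[C@H](c1c(O)cc([C@H](O)[C@@H](C)CCCC[C@@H](Cl)CCCC(Cl)Cl)cc1O)CCCC[C@H](C)[C@@H](O)c1cc(O)cc(O)c1 | intermediate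
23 | (1R,2S,7S,14R,15S,20S)-[7.7]paracyclophane-1,14-diol tetraphenol (target with OH in place of both OCONH2) | CCCC[C@H]1CCCC[C@H](C)[C@@H](O)c2cc(O)c(c(O)c2)[C@H](CCCC(Cl)Cl)CCCC[C@H](C)[C@@H](O)c2cc(O)c1c(O)c2 | intermediate
24 | hexakis(N-trichloroacetylcarbamate) of 23 (all six O acylated) | CCCC[C@H]1CCCC[C@H](C)[C@@H](OC(=O)NC(=O)C(Cl)(Cl)Cl)c2cc(OC(=O)NC(=O)C(Cl)(Cl)Cl)c(c(OC(=O)NC(=O)C(Cl)(Cl)Cl)c2)[C@H](CCCC(Cl)Cl)CCCC[C@H](C)[C@@H](OC(=O)NC(=O)C(Cl)(Cl)Cl)c2cc(OC(=O)NC(=O)C(Cl)(Cl)Cl)c1c(OC(=O)NC(=O)C(Cl)(Cl)Cl)c2 | intermediate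
25 | CNP0135078.1, (1R,2S,7S,14R,15S,20S)-1,14-bis(carbamoyloxy) cyclophane tetraphenol | CCCC[C@H]1CCCC[C@H](C)[C@@H](OC(N)=O)c2cc(O)c(c(O)c2)[C@H](CCCC(Cl)Cl)CCCC[C@H](C)[C@@H](OC(N)=O)c2cc(O)c1c(O)c2 | target

**Step count and risks**

Total step count: 17. Longest linear sequence: 12 steps (steps 1, 2, 8–17).

Steps most likely to fail:

1. Step 16. The enzyme may turn over the seco-chloride slowly or not at all, because C7 is configured opposite to the corresponding centre of its native linear intermediate and the chain may not fold productively; intermolecular alkylation to oligomers and slow loss of chloride during long incubation could then compete. Fallback, setting out from 18 and returning at 23: hydrogenolysis of the four benzyl ethers of 18 (H2, Pd/C) would give the ring-B-blocked hexaol F1. The same alkylase in its intermolecular mode (as in step 8) would alkylate the only free resorcinol C-2 (ring A) with trichlorononene 10 to give the C20-alkylated mono-alkene F2, C20 being set by inversion. Re-benzylation of the phenols (BnBr, K2CO3) would give the tetrabenzyl ether F3, TEMPO/PhI(OAc)2 the aldehyde F4, and (Z)-crotylboration with 12 and (R)-TRIP the diene F5. Ring-closing metathesis (Hoveyda–Grubbs II, high dilution, CH2Cl2, 40 °C) at C16=C17 would close the 22-membered ring to the macrocyclic alkene F6, and H2 over Pd/C (alkene saturation and debenzylation) would return to 23.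

2. Step 15. Palladium hydride may migrate the C16=C17 alkene toward C15 before saturation (epimerisation), and hydrodechlorination or hydrogenolysis of the benzylic C–O bonds may compete with debenzylation. Fallback, setting out from 21 and returning at 22: diimide reduction (2-nitrobenzenesulfonylhydrazide, Et3N) would give the saturated tetrabenzyl ether F7, and Lewis-acid debenzylation (BCl3, pentamethylbenzene, CH2Cl2, −78 °C) would then release 22 without any metal hydride.

3. Step 17. Cleavage of the hindered aryl carbamates may be incomplete, or the benzylic carbamates may be partly lost during the basic methanolysis; the electron-rich phenoxides may also oxidise in air. Fallback, setting out from 23 and returning at 25: phenol-selective acetylation (Ac2O, aq. NaHCO3/THF) would give the tetraacetate F8, trichloroacetyl isocyanate would then acylate only the two carbinols to give the bis(N-trichloroacetylcarbamate) tetraacetate F9, and K2CO3/MeOH would remove the trichloroacetyl groups and the aryl acetates together to give 25.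

Further compounds
F1 | step 16 | 5-[(1R,2S,7S)-7-[2,6-dihydroxy-4-(hydroxymethyl)phenyl]-1-hydroxy-2-methylundecyl]benzene-1,3-diol | CCCC[C@H](c1c(O)cc(CO)cc1O)CCCC[C@H](C)[C@@H](O)c1cc(O)cc(O)c1
F2 | step 16 | 2-[(5R)-9,9-dichloronon-1-en-5-yl]-5-[(1R,2S,7S)-7-[2,6-dihydroxy-4-(hydroxymethyl)phenyl]-1-hydroxy-2-methylundecyl]benzene-1,3-diol | CCCC[C@H](c1c(O)cc(CO)cc1O)CCCC[C@H](C)[C@@H](O)c1cc(O)c([C@H](CCCC(Cl)Cl)CCC=C)c(O)c1
F3 | step 16 | tetra-O-benzyl ether of F2 (four phenols benzylated) | CCCC[C@H](c1c(OCc2ccccc2)cc(CO)cc1OCc1ccccc1)CCCC[C@H](C)[C@@H](O)c1cc(OCc2ccccc2)c([C@H](CCCC(Cl)Cl)CCC=C)c(OCc2ccccc2)c1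
F4 | step 16 | ring-B aldehyde from F3 (CH2OH oxidised to CHO) | CCCC[C@H](c1c(OCc2ccccc2)cc(C=O)cc1OCc1ccccc1)CCCC[C@H](C)[C@@H](O)c1cc(OCc2ccccc2)c([C@H](CCCC(Cl)Cl)CCC=C)c(OCc2ccccc2)c1
F5 | step 16 | diene from F4 carrying the (1R,2S)-1-hydroxy-2-methylbut-3-en-1-yl group on ring B | CCCC[C@H](c1c(OCc2ccccc2)cc([C@H](O)[C@@H](C)C=C)cc1OCc1ccccc1)CCCC[C@H](C)[C@@H](O)c1cc(OCc2ccccc2)c([C@H](CCCC(Cl)Cl)CCC=C)c(OCc2ccccc2)c1
F6 | step 16 | tetra-O-benzyl 16,17-didehydro derivative of 23 (macrocyclic alkene, drawn E) | CCCC[C@H]1CCCC[C@H](C)[C@@H](O)c2cc(OCc3ccccc3)c(c(OCc3ccccc3)c2)[C@H](CCCC(Cl)Cl)CC/C=C/[C@H](C)[C@@H](O)c2cc(OCc3ccccc3)c1c(OCc3ccccc3)c2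
F7 | step 15 | 3,4-dihydro derivative of 21 (saturated tetrabenzyl seco-chloride) | CCCC[C@H](c1c(OCc2ccccc2)cc([C@H](O)[C@@H](C)CCCC[C@@H](Cl)CCCC(Cl)Cl)cc1OCc1ccccc1)CCCC[C@H](C)[C@@H](O)c1cc(OCc2ccccc2)cc(OCc2ccccc2)c1
F8 | step 17 | tetra-O-acetate of 23 (four phenols acetylated) | CCCC[C@H]1CCCC[C@H](C)[C@@H](O)c2cc(OC(C)=O)c(c(OC(C)=O)c2)[C@H](CCCC(Cl)Cl)CCCC[C@H](C)[C@@H](O)c2cc(OC(C)=O)c1c(OC(C)=O)c2
F9 | step 17 | 1,14-bis(N-trichloroacetylcarbamate) of tetraacetate F8 | CCCC[C@H]1CCCC[C@H](C)[C@@H](OC(=O)NC(=O)C(Cl)(Cl)Cl)c2cc(OC(C)=O)c(c(OC(C)=O)c2)[C@H](CCCC(Cl)Cl)CCCC[C@H](C)[C@@H](OC(=O)NC(=O)C(Cl)(Cl)Cl)c2cc(OC(C)=O)c1c(OC(C)=O)c2
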